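(The readings were generated by integration from invented constants, and the scatter is random.)

In a one-step world the single-handed free catalyst takes the left-handed substrate and leaves the other, so conversion stops at half of the charge, with an excess of 100 % of right-handed substrate in what is left. A racemate that stays a racemate is the zero of that scale.

| setting | south-east | flask |
|---|---|---|
| left-handed substrate | 10 mM | 10 mM |
| right-handed substrate | 10 mM | 10 mM |
| gas | 2.4 mM (held) | 2.4 mM (held) |
| free catalyst | 0.93 mM | 0.93 mM |
| impurity | 0.46 mM | 0.46 mM |
| remark | the very flask that is asked about, followed so far |  |
| time |  | 2.5 d |

- south-east (time / h: left-handed substrate / %, right-handed substrate / %, left-handed product / %): 5.00: 32, 35, 32; 10.0: 25, 26, 44; 15.0: 22, 27, 50; 20.0: 25, 27, 50; 25.0: 25, 25, 51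

(each reading ± 1.5 percentage points)

- free catalyst is single-handed; left-handed substrate and right-handed substrate are mirror images of each other, charged as a racemate, each of them at the stated concentration
- at the start none of the gas is in solution
- an excess is below zero if the other one leads

- part of the left-handed substrate and right-handed substrate charged together that has reacted at 2.5 d
- excess of left-handed product over right-handed product in the product at 2.5 d
- excess of right-handed substrate over left-handed substrate among what is left of the two at 2.5 d

The south-east run also stalls near half, yet at 25.0 h its substrates read 25 % and 25 %, with a scatter of 1.5 percentage points. That is the zero of the scale, not its end, so this stall is no resolution. I suspect the catalyst, and I suppose that each impurity takes one free catalyst. The working catalyst is then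

W = 0.470 mM

and the last 3 readings of left-handed product average

P = 10.1 mM

so that

N = P/W = 21.4

This N, the product one working catalyst makes before the stall, its turnover number, turns the question round. For the whole charge of 20.0 mM to react on this W, N has to be 42.6, and the south-east run reads half of that. I therefore commit to c = 50.3 %, eS = 0 %, and eP close to 100 %, since substrates and left-handed product sum to 101 % at the last reading.

The forecast gives c = 50 %, eP = 99 % and, where I differ, eS = 2 %, saying “I expect little change”.

The flask gives c = 50.7 %, eP = 98.5 %, eS = 0 %.

    coupling partner + free catalyst + left-handed substrate → free catalyst + left-handed product (k = 6100 L² mol⁻² min⁻¹)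
    coupling partner + free catalyst + right-handed substrate → free catalyst + right-handed product (k = 45.0 L² mol⁻² min⁻¹)
    left-handed substrate ⇌ right-handed substrate (k = 0.0260 min⁻¹)
    gas ⇌ coupling partner, rate k4*(csat - [coupling partner]) (kL = 0.0280 min⁻¹)
    free catalyst + impurity → spent catalyst A (k = 3300 L mol⁻¹ min⁻¹)
    coupling partner + free catalyst → spent catalyst B (k = 2.00 L mol⁻¹ min⁻¹)

In this flask at 0.138 d, coupling partner goes into left-handed product 23 times as fast as into spent catalyst B, a figure close to N = 21.4. At 2.50 d free catalyst stands at 0 %, with 49.5 % of the catalyst charged as spent catalyst A and 50.5 % as spent catalyst B. A neighbouring flask charged with 2.3 mM of free catalyst has W = 1.84 mM and reaches c = 93.0 % with its free catalyst at 0 %, so its N is 10.1, less than the 21.4 read in the south-east run.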